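**Assumptions (one line each).**
- (S)-Diphenylprolinol TMS ether with (E)-1-nitropropene is taken to give the same syn (2R,3R) sense as with nitrostyrene. If the opposite enantiomer forms, the (R)-catalyst is used.
- The target has a 2,3-trans, 3,4-trans, 2,4-cis tetrahydrofuran, which I take to be the thermodynamically favoured all-trans isomer.

## Retrosynthetic overview
- Disconnect the C2–aryl bond: the 2-aryl-THF comes from Lewis-acid C-arylation of a 3,4-disubstituted lactol (oxocarbenium) with guaiacol, para to OH. This is the only ring-forming step, and it sets C2 anti to the C3 methyl.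
- The lactol is the Nef product of a γ-nitro alcohol. Its trans C3/C4 stereocentres come from one organocatalytic enamine Michael addition of a syringyl propanal to nitropropene.
- The syringyl propanal comes from a Heck reaction of 4-bromo-2,6-dimethoxyphenol with allyl alcohol.
- Both aryl rings come from feedstock phenols (syringol-derived bromide and guaiacol). No protecting groups are used.

## Forward route

**Step 1**
Reactants: 1 (4-bromo-2,6-dimethoxyphenol); 2 (allyl alcohol)
Product: 3 (3-(4-hydroxy-3,5-dimethoxyphenyl)propanal)
Conditions: Pd(OAc)2 (5 mol%), n-Bu4NCl, NaHCO3, DMF, 100 °C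
Reagents that add atoms: allyl alcohol, C=CCO
Why: Jeffery–Heck arylation of allyl alcohol occurs at the terminal carbon, and the resulting enol tautomerises to the 3-arylpropanal. No stereocentre is formed.

**Step 2**
Reactants: 3; 4 ((E)-1-nitropropene); 5 ((S)-diphenylprolinol TMS ether, catalyst)
Product: 6 ((2R,3R)-2-[(4-hydroxy-3,5-dimethoxyphenyl)methyl]-3-methyl-4-nitrobutanal)
Conditions: 5 (10 mol%), PhCO2H (10 mol%), toluene, 0 °C → rt, 24 h
Reagents that add atoms: (E)-1-nitropropene, C/C=C/[N+](=O)[O-]
Why: This is an enamine-catalysed (Hayashi–Jørgensen) Michael addition. The E-enamine of 3 attacks the nitroalkene through a synclinal transition state with one face shielded by the catalyst. This sets C8' and C8 together as the syn adduct, which corresponds to the trans-3,4 pattern after ring closure.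

**Step 3**
Reactants: 6
Product: 7 ((2R,3R)-2-[(4-hydroxy-3,5-dimethoxyphenyl)methyl]-3-methyl-4-nitrobutan-1-ol)
Conditions: NaBH4, MeOH, 0 °C, added to the crude Step 2 mixture
Reagents that add atoms: none
Why: Chemoselective aldehyde reduction leaves the nitro group and phenol intact. Reducing immediately prevents epimerisation of the α-stereocentre. No new stereocentre is formed.

**Step 4**
Reactants: 7
Product: 8 ((3R,4R)-4-[(4-hydroxy-3,5-dimethoxyphenyl)methyl]-3-methyloxolan-2-ol, anomeric mixture)
Conditions: aq. TiCl3, NH4OAc buffer, MeOH/H2O, rt
Reagents that add atoms: water, O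
Why: McMurry-type reductive Nef reaction converts the primary nitro group to the aldehyde under mild, buffered conditions. The γ-hydroxy aldehyde closes spontaneously to the lactol, which protects C3 from enolisation. No stereocentre is changed.

**Step 5**
Reactants: 8; 9 (guaiacol)
Product: 10 (target)
Conditions: Sc(OTf)3 (10 mol%), 4 Å MS, MeNO2/CH2Cl2, 0 °C → rt, guaiacol (4 equiv)
Reagents that add atoms: guaiacol, COc1ccccc1O
Why: Proposed new method: Lewis acid ionises the lactol to a 3,4-trans-disubstituted oxocarbenium. Guaiacol attacks through its carbon para to OH, via a dearomatised Wheland intermediate. The nucleophile approaches anti to the C3 methyl, giving 2,3-trans and 2,4-cis. Reversible ionisation of the p-hydroxybenzylic ether through a p-quinone methide should funnel C2 to the thermodynamic all-trans isomer. The closest known reaction is Friedel–Crafts C-glycosylation of furanose lactols with phenols.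

## Compound list
1 | 4-bromo-2,6-dimethoxyphenol | COc1cc(Br)cc(OC)c1O | starting material
2 | allyl alcohol | C=CCO | starting material
3 | 3-(4-hydroxy-3,5-dimethoxyphenyl)propanal | COc1cc(CCC=O)cc(OC)c1O | intermediate
4 | (E)-1-nitropropene | C/C=C/[N+](=O)[O-] | starting material
5 | (S)-diphenylprolinol TMS ether | C[Si](C)(C)OC(c1ccccc1)(c1ccccc1)[C@@H]1CCCN1 | starting material (catalyst)
6 | (2R,3R)-2-[(4-hydroxy-3,5-dimethoxyphenyl)methyl]-3-methyl-4-nitrobutanal | O=C[C@H](Cc1cc(OC)c(O)c(OC)c1)[C@@H](C)C[N+](=O)[O-] | intermediate
7 | (2R,3R)-2-[(4-hydroxy-3,5-dimethoxyphenyl)methyl]-3-methyl-4-nitrobutan-1-ol | OC[C@H](Cc1cc(OC)c(O)c(OC)c1)[C@@H](C)C[N+](=O)[O-] | intermediate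
8 | (3R,4R)-4-[(4-hydroxy-3,5-dimethoxyphenyl)methyl]-3-methyloxolan-2-ol | OC1OC[C@H](Cc2cc(OC)c(O)c(OC)c2)[C@H]1C | intermediate (anomeric centre unspecified)
9 | guaiacol (2-methoxyphenol) | COc1ccccc1O | starting material
10 | (2R,3R,4R)-2-(4-hydroxy-3-methoxyphenyl)-4-[(4-hydroxy-3,5-dimethoxyphenyl)methyl]-3-methyloxolane | COc1cc([C@@H]2OC[C@H](Cc3cc(OC)c(O)c(OC)c3)[C@H]2C)ccc1O | target

## Totals
Total steps: 5. Longest linear sequence: 5 (1 → 3 → 6 → 7 → 8 → 10).

## Three steps most likely to fail
1. **Step 5 (C-arylation).** The substrate's own electron-rich syringyl ring can attack the oxocarbenium to give a bridged benzobicyclo[3.2.1] product. Acid can also convert the product to an aryltetralin, and ortho-arylation or a poor C2 dr are possible.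
   Fallback: add excess 4-benzyloxy-3-methoxyphenylmagnesium bromide to lactol 8 to give the diol. Close the ring by SN2 at the primary carbon (TsCl/pyridine or PPh3/DIAD), then remove the benzyl group with H2/Pd-C.
2. **Step 4 (Nef of a primary nitroalkane on an oxidation-prone syringol).** Oxime by-products and low yield are likely.
   Fallback: drop the nitro-Michael strategy. Use Brown (E)-crotylboration of 4-benzyloxy-3-methoxybenzaldehyde, then hydroboration and TEMPO lactonisation. Follow with trans-selective α-benzylation using O-benzyl-syringyl benzyl bromide, DIBAL then Et3SiH/BF3 reduction, and H2/Pd-C.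
3. **Step 2 (alkyl nitroalkene with a free phenol).** Low reactivity, dr or ee are the risks.
   Fallback: use a hydrogenation-based route. Stobbe condensation of O-benzyl-syringaldehyde with diethyl succinate, Ru-BINAP hydrogenation, and reduction to the β-benzyl-γ-butyrolactone. Then trans-methylation (LDA/MeI), aryllithium addition with Et3SiH/BF3 reductive etherification, and H2/Pd-C.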